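**Retrosynthetic overview**
- No ring is formed: the naphthoquinone enters intact as menadione. The last bond, C1'–C2', comes from Ni-catalysed coupling of chloromethyl-menadione 15 with the E-vinylalane made by methylalumination of alkyne 13 (this sets 2'E and brings the 3'-methyl).
- Alkyne 13 comes from iodide 10 and a propargyl anion (C2'–C4').
- Key disconnection C16'–C17': the saturated chiral C15 alcohol 3 is joined to allyl sulfone 7, whose sulfonyl-stabilised allyl carbanion is the polarity-reversed form of a prenyl-type electrophile. The coupling is a dehydrative Mitsunobu-type C-alkylation, and the sulfone is then removed with Pd/hydride.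
- Both halves come from one compound, 12-hydroxyfarnesyl acetate 2 (SeO2 on farnesyl acetate 1). One Ir-catalysed asymmetric hydrogenation of its three alkenes gives 3 with all three stereocentres. Bromination, Cu-catalysed isopentyl coupling and Pd-catalysed sulfination give 7.

Assumptions: (2E,6E)-farnesyl acetate is bought as the single E,E isomer. Primed locants are those of the target side chain; the target is read from the SMILES as 7'S,11'R,15'R.

**Step 1**
Reactants: 1 (2E,6E)-farnesyl acetate
Product: 2 (2E,6E,10E)-12-hydroxy-3,7,11-trimethyldodeca-2,6,10-trien-1-yl acetate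
Conditions: SeO2 (0.3 equiv), t-BuOOH (70% aq, 3 equiv), salicylic acid (0.1 equiv), CH2Cl2, 0 °C → rt
Reagents that add atoms: selenium dioxide (O=[Se]=O); tert-butyl hydroperoxide (CC(C)(C)OO)
Why: Sharpless-type SeO2/TBHP allylic oxidation (ene reaction then [2,3]-shift) is selective for the E-methyl of the terminal isopropylidene, so the CH2OH is installed with 10E geometry and the acetate end stays differentiated.

**Step 2**
Reactants: 2 (2E,6E,10E)-12-hydroxy-3,7,11-trimethyldodeca-2,6,10-trien-1-yl acetate
Product: 3 (3S,7R,11R)-12-hydroxy-3,7,11-trimethyldodecyl acetate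
Conditions: H2 (50 bar), [Ir(cod)(pyridine–phosphinite)]BArF (Pfaltz type, 1–2 mol %; the antipode of the catalyst that turns (2E,6E)-farnesol into (3R,7R)-hexahydrofarnesol), CH2Cl2, rt
Reagents that add atoms: none
Why: Ir–N,P-catalysed asymmetric hydrogenation of trisubstituted alkenes; all three E-alkenes have the same local shape (H on the head-side carbon, methyl on the tail-side carbon), so one catalyst enantiomer adds H2 to the same face of each and sets 3S, 7R and 11R (later C7', C11', C15') under catalyst control.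

**Step 3**
Reactants: 2 (2E,6E,10E)-12-hydroxy-3,7,11-trimethyldodeca-2,6,10-trien-1-yl acetate
Product: 4 (2E,6E,10E)-12-bromo-3,7,11-trimethyldodeca-2,6,10-trien-1-yl acetate
Conditions: CBr4, PPh3, CH2Cl2, 0 °C
Reagents that add atoms: tetrabromomethane (BrC(Br)(Br)Br)
Why: Appel reaction; SN2 at the primary allylic carbinol keeps the 10E geometry and leaves the acetate alone.

**Step 4**
Reactants: 4 (2E,6E,10E)-12-bromo-3,7,11-trimethyldodeca-2,6,10-trien-1-yl acetate; 5 isopentylmagnesium bromide
Product: 6 (2E,6E,10E)-3,7,11,15-tetramethylhexadeca-2,6,10-trien-1-yl acetate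
Conditions: 5 (1.3 equiv), Li2CuCl4 (5 mol %), THF, −78 °C, quench cold
Reagents that add atoms: none
Why: Kochi-type Cu-catalysed Grignard/allylic bromide coupling; attack at the unhindered CH2Br (SN2, 10E retained) is far faster at −78 °C than addition to the ester or substitution of the allylic acetate, and it installs the saturated tail C29'–C32'.

**Step 5**
Reactants: 6 (2E,6E,10E)-3,7,11,15-tetramethylhexadeca-2,6,10-trien-1-yl acetate
Product: 7 {[(2E,6E,10E)-3,7,11,15-tetramethylhexadeca-2,6,10-trien-1-yl]sulfonyl}benzene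
Conditions: PhSO2Na (2 equiv), Pd(PPh3)4 (3 mol %), THF/MeOH, rt, stopped at full conversion
Reagents that add atoms: sodium benzenesulfinate ([Na+].[O-]S(=O)c1ccccc1)
Why: Tsuji–Trost allylic substitution; the sulfinate attacks through sulfur at the primary terminus of the π-allyl complex and gives the linear E-allyl sulfone.

**Step 6 (key step)**
Reactants: 3 (3S,7R,11R)-12-hydroxy-3,7,11-trimethyldodecyl acetate; 7 {[(2E,6E,10E)-3,7,11,15-tetramethylhexadeca-2,6,10-trien-1-yl]sulfonyl}benzene
Product: 8 (3S,7R,11R,13RS,14E,18E,22E)-3,7,11,15,19,23,27-heptamethyl-13-(phenylsulfonyl)octacosa-14,18,22-trien-1-yl acetate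
Conditions: Me3P=CHCN (CMMP, 1.5 equiv), 7 (1.3 equiv), toluene, 110 °C, sealed tube
Reagents that add atoms: none
Why: Tsunoda Mitsunobu-type C-alkylation: the ylide deprotonates allyl sulfone 7 (pKa about 23) and turns the primary OH of 3 into an alkoxyphosphonium leaving group, so the sulfonyl-stabilised allyl carbanion (the polarity-reversed form of allylic acetate 6) displaces it by SN2 and joins C17' to C16', two carbons that are both electrophilic in their native form; the neutral conditions spare the acetate, C11 of 3 is not involved, and the new sulfone-bearing centre (both epimers) is erased in step 7.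

**Step 7**
Reactants: 8 (3S,7R,11R,13RS,14E,18E,22E)-3,7,11,15,19,23,27-heptamethyl-13-(phenylsulfonyl)octacosa-14,18,22-trien-1-yl acetate
Product: 9 (3S,7S,11R,14E,18E,22E)-3,7,11,15,19,23,27-heptamethyloctacosa-14,18,22-trien-1-ol
Conditions: PdCl2(dppp) (5 mol %), LiEt3BH (5 equiv), THF, 0 °C → rt
Reagents that add atoms: none
Why: Pd-catalysed reductive desulfonylation of an allylic sulfone; hydride is delivered to the π-allyl carbon that carried the sulfone, so the C18'=C19' position and E geometry are kept, and the same hydride cleaves the acetate to free the C5' alcohol (the 7S label is only a CIP priority change; no centre is touched).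

**Step 8**
Reactants: 9 (3S,7S,11R,14E,18E,22E)-3,7,11,15,19,23,27-heptamethyloctacosa-14,18,22-trien-1-ol
Product: 10 (3S,7S,11R,14E,18E,22E)-1-iodo-3,7,11,15,19,23,27-heptamethyloctacosa-14,18,22-triene
Conditions: I2, PPh3, imidazole, CH2Cl2, 0 °C → rt
Reagents that add atoms: iodine (II)
Why: Appel-type (Garegg–Samuelsson) iodination of a primary alcohol; the isolated trisubstituted alkenes are inert.

**Step 9**
Reactants: 10 (3S,7S,11R,14E,18E,22E)-1-iodo-3,7,11,15,19,23,27-heptamethyloctacosa-14,18,22-triene; 11 1-(trimethylsilyl)prop-1-yne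
Product: 13 (6S,10R,14R,17E,21E,25E)-6,10,14,18,22,26,30-heptamethylhentriaconta-17,21,25-trien-1-yne, via TMS-alkyne 12 (not isolated)
Conditions: 11 (1.5 equiv), n-BuLi, THF, −78 → −20 °C; add 10, −78 °C → rt; then MeOH, K2CO3, rt
Reagents that add atoms: none
Why: SN2 alkylation of lithiated 1-TMS-propyne at its propargylic carbon with the primary iodide adds C2'–C4', and methanolysis of the C–Si bond frees the terminal alkyne.

**Step 10**
Reactants: 14 menadione (2-methylnaphthalene-1,4-dione)
Product: 15 2-(chloromethyl)-3-methylnaphthalene-1,4-dione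
Conditions: 37% aq. HCHO, HCl (g), AcOH, rt, dark
Reagents that add atoms: formaldehyde (C=O); hydrogen chloride (Cl)
Why: Blanc-type chloromethylation at the only free quinone position (C3) gives the C1' electrophile in one step.

**Step 11**
Reactants: 13 (6S,10R,14R,17E,21E,25E)-6,10,14,18,22,26,30-heptamethylhentriaconta-17,21,25-trien-1-yne; 15 2-(chloromethyl)-3-methylnaphthalene-1,4-dione
Product: 17 2-methyl-3-[(2E,7S,11R,15R,18E,22E,26E)-3,7,11,15,19,23,27,31-octamethyldotriaconta-2,18,22,26-tetraen-1-yl]naphthalene-1,4-dione, via vinylalane 16 (not isolated)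
Conditions: Me3Al (2 equiv), Cp2ZrCl2 (0.25 equiv), (CH2Cl)2, rt; strip excess Me3Al; then 15, NiCl2(PPh3)2/n-BuLi (5 mol % Ni(0)), THF, −20 °C → rt
Reagents that add atoms: trimethylaluminium (C[Al](C)C)
Why: Negishi Zr-catalysed methylalumination adds Me and Al syn across the terminal alkyne (Me to C3', Al to C2'), and Lipshutz-type Ni(0) coupling of the vinylalane with the chloromethyl quinone proceeds with retention, giving the 2'E alkene and the free quinone directly; remote trisubstituted alkenes do not react.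

**Compound list**
1 | (2E,6E)-farnesyl acetate | CC(=O)OC/C=C(\C)CC/C=C(\C)CCC=C(C)C | starting material
2 | (2E,6E,10E)-12-hydroxy-3,7,11-trimethyldodeca-2,6,10-trien-1-yl acetate | CC(=O)OC/C=C(\C)CC/C=C(\C)CC/C=C(\C)CO | intermediate
3 | (3S,7R,11R)-12-hydroxy-3,7,11-trimethyldodecyl acetate | CC(=O)OCC[C@@H](C)CCC[C@@H](C)CCC[C@@H](C)CO | intermediate
4 | (2E,6E,10E)-12-bromo-3,7,11-trimethyldodeca-2,6,10-trien-1-yl acetate | CC(=O)OC/C=C(\C)CC/C=C(\C)CC/C=C(\C)CBr | intermediate
5 | isopentylmagnesium bromide | CC(C)CC[Mg]Br | starting material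
6 | (2E,6E,10E)-3,7,11,15-tetramethylhexadeca-2,6,10-trien-1-yl acetate | CC(=O)OC/C=C(\C)CC/C=C(\C)CC/C=C(\C)CCCC(C)C | intermediate
7 | {[(2E,6E,10E)-3,7,11,15-tetramethylhexadeca-2,6,10-trien-1-yl]sulfonyl}benzene | O=S(=O)(C/C=C(\C)CC/C=C(\C)CC/C=C(\C)CCCC(C)C)c1ccccc1 | intermediate
8 | (3S,7R,11R,13RS,14E,18E,22E)-3,7,11,15,19,23,27-heptamethyl-13-(phenylsulfonyl)octacosa-14,18,22-trien-1-yl acetate | CC(=O)OCC[C@@H](C)CCC[C@@H](C)CCC[C@@H](C)CC(/C=C(\C)CC/C=C(\C)CC/C=C(\C)CCCC(C)C)S(=O)(=O)c1ccccc1 | intermediate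
9 | (3S,7S,11R,14E,18E,22E)-3,7,11,15,19,23,27-heptamethyloctacosa-14,18,22-trien-1-ol | OCC[C@@H](C)CCC[C@@H](C)CCC[C@@H](C)CC/C=C(\C)CC/C=C(\C)CC/C=C(\C)CCCC(C)C | intermediate
10 | (3S,7S,11R,14E,18E,22E)-1-iodo-3,7,11,15,19,23,27-heptamethyloctacosa-14,18,22-triene | ICC[C@@H](C)CCC[C@@H](C)CCC[C@@H](C)CC/C=C(\C)CC/C=C(\C)CC/C=C(\C)CCCC(C)C | intermediate
11 | 1-(trimethylsilyl)prop-1-yne | CC#C[Si](C)(C)C | starting material
12 | trimethyl[(6S,10R,14R,17E,21E,25E)-6,10,14,18,22,26,30-heptamethylhentriaconta-17,21,25-trien-1-yn-1-yl]silane | C[Si](C)(C)C#CCCC[C@@H](C)CCC[C@@H](C)CCC[C@@H](C)CC/C=C(\C)CC/C=C(\C)CC/C=C(\C)CCCC(C)C | intermediate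
13 | (6S,10R,14R,17E,21E,25E)-6,10,14,18,22,26,30-heptamethylhentriaconta-17,21,25-trien-1-yne | C#CCCC[C@@H](C)CCC[C@@H](C)CCC[C@@H](C)CC/C=C(\C)CC/C=C(\C)CC/C=C(\C)CCCC(C)C | intermediate
14 | menadione (2-methylnaphthalene-1,4-dione) | CC1=CC(=O)c2ccccc2C1=O | starting material
15 | 2-(chloromethyl)-3-methylnaphthalene-1,4-dione | CC1=C(CCl)C(=O)c2ccccc2C1=O | intermediate
16 | dimethyl[(1E,6S,10R,14R,17E,21E,25E)-2,6,10,14,18,22,26,30-octamethylhentriaconta-1,17,21,25-tetraen-1-yl]alumane | C[Al](C)/C=C(\C)CCC[C@@H](C)CCC[C@@H](C)CCC[C@@H](C)CC/C=C(\C)CC/C=C(\C)CC/C=C(\C)CCCC(C)C | intermediate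
17 | 2-methyl-3-[(2E,7S,11R,15R,18E,22E,26E)-3,7,11,15,19,23,27,31-octamethyldotriaconta-2,18,22,26-tetraen-1-yl]naphthalene-1,4-dione | CC1=C(C/C=C(\C)CCC[C@@H](C)CCC[C@@H](C)CCC[C@@H](C)CC/C=C(\C)CC/C=C(\C)CC/C=C(\C)CCCC(C)C)C(=O)c2ccccc2C1=O | target

**Totals**
Total step count: 11. Longest linear sequence: 9 steps (steps 1, 3, 4, 5, 6, 7, 8, 9, 11).

**Three steps most likely to fail, with fallbacks**

Step 2 (one-pot triple asymmetric hydrogenation). The allylic-alcohol alkene and the allylic-acetate alkene may not follow the same facial sense or selectivity as the isolated alkene, which would give diastereomers that are hard to separate. The fallback sets out from 2 and comes back at 3. The free OH is first used as a directing group: Noyori hydrogenation with Ru(OAc)2[BINAP] (the BINAP enantiomer that gives 11R; H2, MeOH) reduces only the C10=C11 allylic-alcohol alkene and gives (2E,6E,11R)-12-hydroxy-3,7,11-trimethyldodeca-2,6-dien-1-yl acetate F1. The two remaining alkenes, now the plain O-protected farnesol pattern for which the Ir catalyst is best precedented, are then reduced with the Ir catalyst of step 2 to give 3.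

Step 5 (Pd-catalysed sulfination). Syn/anti isomerisation of the π-allyl intermediate, or reversible sulfinate addition, may erode the 2E geometry. The fallback sets out from 6 and comes back at 7 without any π-allyl intermediate. Methanolysis (K2CO3, MeOH) gives (2E,6E,10E)-3,7,11,15-tetramethylhexadeca-2,6,10-trien-1-ol F2. PBr3 (Et2O, −10 °C) gives (2E,6E,10E)-1-bromo-3,7,11,15-tetramethylhexadeca-2,6,10-triene F3. Direct SN2 with PhSO2Na in DMF at rt then gives 7.

Step 6 (Mitsunobu-type C-alkylation). The β-branched carbinol carbon of 3 and the bulky long-chain allyl sulfone may react too slowly with the phosphorane. The fallback sets out from 3 and comes back at 8 by the classical two-stage carbanion alkylation. I2/PPh3/imidazole converts 3 into (3S,7R,11R)-12-iodo-3,7,11-trimethyldodecyl acetate F4. Sulfone 7 is deprotonated with exactly one equivalent of n-BuLi (THF/DMPU, −78 °C), so the acetate meets only the stabilised allyl anion, and is alkylated with F4 at −78 → −20 °C to give 8.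

**Further compounds**
F1 | step 2 | (2E,6E,11R)-12-hydroxy-3,7,11-trimethyldodeca-2,6-dien-1-yl acetate | CC(=O)OC/C=C(\C)CC/C=C(\C)CCC[C@@H](C)CO
F2 | step 5 | (2E,6E,10E)-3,7,11,15-tetramethylhexadeca-2,6,10-trien-1-ol | OC/C=C(\C)CC/C=C(\C)CC/C=C(\C)CCCC(C)C
F3 | step 5 | (2E,6E,10E)-1-bromo-3,7,11,15-tetramethylhexadeca-2,6,10-triene | BrC/C=C(\C)CC/C=C(\C)CC/C=C(\C)CCCC(C)C
F4 | step 6 | (3S,7R,11R)-12-iodo-3,7,11-trimethyldodecyl acetate | CC(=O)OCC[C@@H](C)CCC[C@@H](C)CCC[C@@H](C)CI
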